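## The problem

The target, compound 18, is a biisoflavone. A daidzein unit (7,4'-dihydroxyisoflavone) and a genistein unit (5,7,4'-trihydroxyisoflavone) are joined by one aryl–aryl bond from daidzein C8 to genistein C3'. This bond lies between O1 and the 7-oxygen on daidzein ring A and next to the 4'-oxygen on genistein ring B. It therefore has to be made at the more crowded of two electronically similar positions on each side (C8 against C6, C3' against C5'). The molecule has no stereocentre, and the biaryl axis carries only small ortho groups and is drawn without a descriptor. The task is therefore regiocontrol, and no stereocentre is available to control anything else. Five free phenols make the final compound electron-rich and easily oxidised. Both pyranones are vinylogous esters whose C2 is opened by hydroxide and amines. The phenols are therefore best carried as methyl ethers to the last step, and nucleophilic bases must be avoided once a chromone is present. The enabling feature is genistein ring B, a 1,3,4-trisubstituted benzene in which the C4' oxygen is para to C1' (bonded to genistein C3) and ortho to C3' (bonded to daidzein C8). This is the pattern left by the "para" Diels–Alder adduct of a 2-silyloxy-3-arylbuta-1,3-diene with an acetylenic ketone after dehydrogenation. Ring B can thus be grown on C8 of an intact daidzein nucleus, and the hindered biaryl coupling is avoided.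

## Retrosynthesis

**18 from 17.** The three O–CH3 bonds on daidzein O7, daidzein O4' and the ring-B oxygen are the last bonds cut. Methyl is preferred over benzyl or silyl because the 4'-methyl ether is already present in formononetin 1. Methyl ethers also survive every later condition (a Claisen rearrangement above 200 °C, palladium, quinone oxidation, thallium, boron trifluoride). The genistein 5- and 7-hydroxyls need no protection because they arrive late on unprotected phloroglucinol 15. The forward step must cleave three aryl methyl ethers without harming two pyranones.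

**17 from 14 and 15 through 16.** The genistein pyranone is opened at C4–C4a (aryl ketone bond) and at C2 (the one-carbon unit between C3 and O1). This gives arylacetic acid 14 and phloroglucinol 15 by way of deoxybenzoin 16. A cross-coupling of a 3-halochromone with a ring-B organometallic was considered. It would need a metal on ring B, whereas the cycloaddition delivers an acyl carbon there, so the deoxybenzoin route uses what the key step leaves. Compound 15 is symmetrical, so the acylation has no regiochemical question. The forward reaction is a Friedel–Crafts acylation and a formylative ring closure in one flask.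

**14 from 13 from 12.** The acetic acid side chain is traced to an acetyl group by an oxidative 1,2-aryl shift and ester hydrolysis. The C1'–acyl bond of ketone 12 is broken and C1' is rebonded to the former methyl carbon, which gives ester 13 and then acid 14. The dienophile of the key step must carry its acceptor directly on the alkyne, so ring B is necessarily formed as an acetophenone. The rearrangement works best when the migrating ring has a para-alkoxy group, which 12 has. The hydrolysis must be acidic to spare the pyranone.

**12 from 11 from 10.** The methyl ether 12 comes from aryl silyl ether 11 by silyl-to-methyl exchange, and 11 comes from cyclohexadiene 10 by loss of two hydrogens. The exchange is made because a methyl ether tolerates the thallium oxidation and the later Lewis acids better than a silyl ether or a free para-acylphenol. The dehydrogenation needs a mild hydride acceptor, because 10 is a doubly allylic 1,4-diene.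

**10 from 8 and 9.** Ring B is disconnected at C5'–C6' and C2'–C1' into silyloxydiene 8 and but-3-yn-2-one 9.
- The neighbouring cut is the biaryl bond C8–C3' itself. It would require a metal-mediated coupling at a doubly ortho-substituted position and separate regiocontrol on both rings.
- The cycloaddition moves the regiochemical question to the orbital coefficients of a diene with one strong donor.
- Compound 8 is a daidzein dimethyl ether with a four-carbon side chain, and 9 is commercial.
- The forward reaction must be para-selective and must overcome the hindrance of a twisted 3-aryl group.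

**8 from 7 from 6.** The O–Si bond of 8 is cut to give enone 7. The C2' methylene of 7 is removed as a one-carbon electrophile to give arylacetone 6. Enolisation of 7 can occur only at the methyl group, so the diene forms as a single constitutional isomer. The methylenation of 6 must take place at the benzylic carbon and not at the methyl group.

**6 from 5 from 4 from 3 from 1 and 2.**
- Ketone 6 is the Wacker product of allyl arene 5.
- Compound 5 is the methyl ether of phenol 4. Methylation comes before the oxidation because a free ortho phenol would cyclise onto the palladium-bound alkene.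
- The C8–carbon bond of 4 is cut by a retro-Claisen disconnection to allyl ether 3.
- Ether 3 is made from formononetin 1 and allyl bromide 2.
- Direct electrophilic substitution of 1 was the alternative. It would have to distinguish C8 from C6, whereas the sigmatropic shift of a 7-allyloxychromone goes to C8.

## Roads not taken

**Alternative 1:** The daidzein pyranone is cut at C4a–C4, C4–C3 and O1–C2. This leaves biaryl ortho-iodophenol A2, carbon monoxide A4 and enamine A3, the morpholine enamine of 4-methoxyphenylacetaldehyde.
- **Forward key step:** Under Pd(OAc)2 with P(tBu)3, zerovalent palladium inserts into the C–I bond, A4 is taken up, and the acylpalladium species acylates the β-carbon of A3. The phenol then closes onto the iminium carbon with loss of the amine to give arylacetate A1.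
- **Merits:** A1 is the same compound as 13, so the two routes share their last four steps. The acetate handle arrives intact, so the thallium oxidation and the silyl-to-methyl exchange are not needed. The biaryl bond is made earlier between two simple benzenes.
- **Weak points:**
  - A2 is a 1,2,3,4-tetrasubstituted benzene. Its iodine must sit ortho to the hydroxyl and para to the methoxy group, while the position para to the hydroxyl is equally activated and less hindered. Simple iodination is therefore unlikely to suffice, and directed metalation would add steps.
  - Acylation of an enamine by an acylpalladium species next to a free phenol has less precedent than the carbonylative alkyne route to flavones.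
  - A3 derives from an aldehyde prone to self-condensation and is sensitive to water.
  - The daidzein core, which can be bought complete in 1, would have to be built.
- **Comparison:** Alternative 1 is more convergent and avoids thallium, which are real advantages. The chosen plan sets against it that both substitution sites are fixed by pericyclic reactions (Claisen rearrangement, para rule), that no position depends on electrophilic selectivity, and that it starts from an intact isoflavone without toxic gas.

**Alternative 2:** Daidzein ring A is disconnected around the aryl–carbon bond into cyclobutenone A7 and aryl siloxyalkyne A6.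
- **Forward key step:** Heating opens A7 to a vinylketene. A [2+2] addition to A6, a second ring opening, a six-electron electrocyclisation and tautomerisation then give 2-aryl resorcinol monosilyl ether A5.
- **Merits:** The mechanism places the aryl group between a free hydroxyl (future O1) and a silyl ether (future O7), so the two oxygens are differentiated without protecting-group steps. The hindered aryl is a spectator on the alkyne. The bromine of A5 is a handle for the genistein half.
- **Weak points:**
  - After the key step neither pyranone exists, so two separate acylation and ring-closure sequences are needed.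
  - The first acylation of A5 must go ortho to the free hydroxyl and not para to it.
  - The bromide must still be homologated to an arylacetic acid.
  - A7 is volatile and unstable, and A6 needs ynolate chemistry and is moisture-sensitive. Both must be prepared.
- **Comparison:** The cascade of alternative 2 is probably more reliable than the cycloaddition chosen here, because its hindered aryl does not twist a diene. The chosen plan sets against this a much shorter route, since half of the carbon skeleton is bought as 1 and only one pyranone is built.

**Alternative 3:** The biaryl bond itself is cut between two intact isoflavones, tied together as di-tert-butylsilylene bis(aryl ether) A9. The iodine is placed on daidzein C8, and the genistein half is the 4'-phenol A10.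
- **Forward key step:** A Pd(OAc)2-catalysed intramolecular C–H arylation forms the C8–C3' bond and closes a temporary seven-membered dioxasilepine, A8. Fluoride and ether cleavage would then release the target.
- **Merits:** This is the most convergent plan and could need about half the steps. The target is an ortho,ortho'-biphenol, which is the product class such a tether gives. With iodine on C8, the C–H partner is a symmetrical para-oxygenated ring, so no regiochemical question remains.
- **Weak points:**
  - A10, with only its 4'-hydroxyl free, needs its own deoxybenzoin synthesis.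
  - The unsymmetrical silane must be assembled by two successive silylations without scrambling.
  - The arylation conditions (carbonate or carboxylate base, temperatures above 100 °C, polar solvent) expose two base-sensitive pyranones. Each has a C2–H bond that can itself be palladated.
- **Comparison:** Alternative 3 is clearly better in step economy and convergence. The chosen plan sets against this that every step keeps the chromone under neutral or acidic conditions, that the site of each bond is decided by pericyclic rules, and that no metal has to choose among several C–H bonds.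

Key step: step 7

Assumption: the target is drawn without an axial descriptor, so the biaryl axis with three small ortho substituents is treated as configurationally labile and no atroposelective step is planned.

## Route

Step 1
Reactants: 1 formononetin (7-hydroxy-3-(4-methoxyphenyl)-4H-chromen-4-one); 2 allyl bromide
Product: 3 7-(allyloxy)-3-(4-methoxyphenyl)-4H-chromen-4-one
Conditions: K2CO3, acetone, reflux
Reagents that add atoms: none
Why: Williamson etherification of the acidic 7-hydroxyl (para to the pyranone carbonyl); carbonate in acetone is not nucleophilic enough to open the pyranone.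

Step 2
Reactants: 3 7-(allyloxy)-3-(4-methoxyphenyl)-4H-chromen-4-one
Product: 4 8-allyl-7-hydroxy-3-(4-methoxyphenyl)-4H-chromen-4-one
Conditions: PhNEt2, 210 °C
Reagents that add atoms: none
Why: Aromatic Claisen rearrangement ([3,3]-sigmatropic shift, then tautomerisation); in 7-allyloxychromones the C7–C8 bond has the higher double-bond character, so the allyl group should migrate to C8 and not to C6.

Step 3
Reactants: 4 8-allyl-7-hydroxy-3-(4-methoxyphenyl)-4H-chromen-4-one
Product: 5 8-allyl-7-methoxy-3-(4-methoxyphenyl)-4H-chromen-4-one
Conditions: MeI, K2CO3, acetone, reflux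
Reagents that add atoms: iodomethane, CI
Why: O-Methylation of the phenol (Williamson); it prevents the ortho hydroxyl from adding to the palladium-activated alkene in step 4, which would give a benzofuran.

Step 4
Reactants: 5 8-allyl-7-methoxy-3-(4-methoxyphenyl)-4H-chromen-4-one
Product: 6 7-methoxy-3-(4-methoxyphenyl)-8-(2-oxopropyl)-4H-chromen-4-one
Conditions: PdCl2 (cat.), CuCl, O2 (1 atm), DMF/H2O, rt
Reagents that add atoms: water, O
Why: Tsuji–Wacker oxidation; Markovnikov hydroxypalladation of the terminal alkene by divalent palladium and β-hydride elimination give the methyl ketone, and CuCl with O2 reoxidises zerovalent palladium.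

Step 5
Reactants: 6 7-methoxy-3-(4-methoxyphenyl)-8-(2-oxopropyl)-4H-chromen-4-one
Product: 7 7-methoxy-3-(4-methoxyphenyl)-8-(3-oxobut-1-en-2-yl)-4H-chromen-4-one
Conditions: (CH2O)n, iPr2NH2+ CF3CO2−, CF3CO2H (cat.), THF, reflux
Reagents that add atoms: formaldehyde (as paraformaldehyde), C=O
Why: Mannich-type α-methylenation (aminomethylation of the enol, then β-elimination of the amine); under acid the ketone should react through its more substituted, aryl-conjugated enol, so the methylene enters at the benzylic carbon.

Step 6
Reactants: 7 7-methoxy-3-(4-methoxyphenyl)-8-(3-oxobut-1-en-2-yl)-4H-chromen-4-one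
Product: 8 8-[3-(tert-butyldimethylsilyloxy)buta-1,3-dien-2-yl]-7-methoxy-3-(4-methoxyphenyl)-4H-chromen-4-one
Conditions: TBSOTf, Et3N, CH2Cl2, 0 °C
Reagents that add atoms: tert-butyldimethylsilyl trifluoromethanesulfonate, CC(C)(C)[Si](C)(C)OS(=O)(=O)C(F)(F)F
Why: Soft enolisation and O-silylation of a methyl ketone (silyl enol ether formation); the methyl group is the only enolisable position, so the 2-silyloxydiene should form as one constitutional isomer.

Step 7
Reactants: 8 8-[3-(tert-butyldimethylsilyloxy)buta-1,3-dien-2-yl]-7-methoxy-3-(4-methoxyphenyl)-4H-chromen-4-one; 9 but-3-yn-2-one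
Product: 10 8-[5-acetyl-2-(tert-butyldimethylsilyloxy)cyclohexa-1,4-dien-1-yl]-7-methoxy-3-(4-methoxyphenyl)-4H-chromen-4-one
Conditions: 9 (excess), BHT (cat.), PhMe, sealed tube, 110 °C
Reagents that add atoms: none
Why: The reaction is a thermal, concerted, normal-electron-demand [4+2] cycloaddition between the s-cis conformer of silyloxydiene 8 (HOMO raised by the enol-ether oxygen) and ynone 9 (LUMO lowered by the acetyl group). The closest known reaction type is the Diels–Alder addition of 2-silyloxybuta-1,3-dienes to acetylenic ketones and esters, which gives 1,4-cyclohexadienes that are dehydrogenated to para-acylphenol ethers. The six-membered carbocycle (the future ring B of the genistein half) closes by suprafacial bond formation at both diene termini in one step, making C5'–C6' and C2'–C1' together. No stereocentre arises, because the alkyne supplies two sp2 carbons and the diene termini become CH2 groups. The step needs regioselectivity: the silyloxy oxygen puts the largest HOMO coefficient on the adjacent terminus (future C5'), which bonds to the unsubstituted β-carbon of 9 with the largest LUMO coefficient, so the acetyl group ends para to oxygen. The daidzein substituent on C3 of the diene would direct the other way if it were conjugated, but O1 and the 7-methoxy group twist it out of the diene plane, so the oxygen donor decides. The chromone C2=C3 bond is an electron-rich vinylogous ester alkene and should not act as a dienophile toward an electron-rich diene. Excess volatile 9, a sealed vessel and a radical inhibitor answer the slow reaction expected of the hindered diene.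

Step 8
Reactants: 10 8-[5-acetyl-2-(tert-butyldimethylsilyloxy)cyclohexa-1,4-dien-1-yl]-7-methoxy-3-(4-methoxyphenyl)-4H-chromen-4-one
Product: 11 8-[5-acetyl-2-(tert-butyldimethylsilyloxy)phenyl]-7-methoxy-3-(4-methoxyphenyl)-4H-chromen-4-one
Conditions: DDQ, PhMe, rt
Reagents that add atoms: none
Why: Quinone dehydrogenation of a 1,4-cyclohexadiene; hydride is abstracted from a doubly allylic CH2 to a cation stabilised by the silyloxy group, and proton loss gives the arene with the oxygen retained as an aryl silyl ether.

Step 9
Reactants: 11 8-[5-acetyl-2-(tert-butyldimethylsilyloxy)phenyl]-7-methoxy-3-(4-methoxyphenyl)-4H-chromen-4-one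
Product: 12 8-(5-acetyl-2-methoxyphenyl)-7-methoxy-3-(4-methoxyphenyl)-4H-chromen-4-one
Conditions: CsF, MeI, DMF, rt
Reagents that add atoms: iodomethane, CI
Why: One-pot fluoride desilylation and O-alkylation; the cesium phenoxide, stabilised by the para acetyl group, is methylated in situ, giving an ether that tolerates the oxidation in step 10.

Step 10
Reactants: 12 8-(5-acetyl-2-methoxyphenyl)-7-methoxy-3-(4-methoxyphenyl)-4H-chromen-4-one
Product: 13 methyl 2-{4-methoxy-3-[7-methoxy-3-(4-methoxyphenyl)-4-oxo-4H-chromen-8-yl]phenyl}acetate
Conditions: Tl(NO3)3·3H2O, MeOH, HClO4 (cat.), rt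
Reagents that add atoms: methanol, CO
Why: Thallium trinitrate oxidative rearrangement of an aryl methyl ketone; trivalent thallium oxythallates the enol, and the para-methoxyaryl ring migrates as monovalent thallium leaves, giving the methyl arylacetate. Isoflavones are themselves made with this reagent, so the pyranone should survive.

Step 11
Reactants: 13 methyl 2-{4-methoxy-3-[7-methoxy-3-(4-methoxyphenyl)-4-oxo-4H-chromen-8-yl]phenyl}acetate
Product: 14 2-{4-methoxy-3-[7-methoxy-3-(4-methoxyphenyl)-4-oxo-4H-chromen-8-yl]phenyl}acetic acid
Conditions: 2 M HCl, 1,4-dioxane, 90 °C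
Reagents that add atoms: water, O
Why: Acid-catalysed ester hydrolysis; it is chosen over saponification because hydroxide attacks C2 of the pyranone, whereas the chromone and the aryl methyl ethers are stable to dilute mineral acid.

Step 12
Reactants: 14 2-{4-methoxy-3-[7-methoxy-3-(4-methoxyphenyl)-4-oxo-4H-chromen-8-yl]phenyl}acetic acid; 15 phloroglucinol
Product: 17 8-[5-(5,7-dihydroxy-4-oxo-4H-chromen-3-yl)-2-methoxyphenyl]-7-methoxy-3-(4-methoxyphenyl)-4H-chromen-4-one (biisoflavone trimethyl ether), via trihydroxydeoxybenzoin 16 (not isolated)
Conditions: BF3·OEt2, 85 °C; then DMF, MsCl, 70 °C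
Reagents that add atoms: N,N-dimethylformamide, CN(C)C=O
Why: Friedel–Crafts acylation of symmetrical phloroglucinol by the acid in BF3·OEt2 gives the deoxybenzoin as its boron chelate. A Vilsmeier-type reagent from DMF and MsCl then formylates the activated methylene, and the ortho hydroxyl closes the pyranone with loss of dimethylamine (deoxybenzoin route to isoflavones).

Step 13
Reactants: 17 8-[5-(5,7-dihydroxy-4-oxo-4H-chromen-3-yl)-2-methoxyphenyl]-7-methoxy-3-(4-methoxyphenyl)-4H-chromen-4-one
Product: 18 8-[5-(5,7-dihydroxy-4-oxo-4H-chromen-3-yl)-2-hydroxyphenyl]-7-hydroxy-3-(4-hydroxyphenyl)-4H-chromen-4-one (target)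
Conditions: BBr3 (excess), CH2Cl2, −78 °C to rt; then H2O
Reagents that add atoms: none
Why: Lewis-acid cleavage of three aryl methyl ethers (bromide attacks the methyl group of each boron-complexed ether); the pyranones and free phenols tolerate BBr3, and hydrolysis of the aryl borates releases the pentaphenol.

## Compound list

1 | formononetin (7-hydroxy-3-(4-methoxyphenyl)-4H-chromen-4-one) | O=c1c(-c2ccc(OC)cc2)coc2cc(O)ccc12 | starting material
2 | allyl bromide | C=CCBr | starting material
3 | 7-(allyloxy)-3-(4-methoxyphenyl)-4H-chromen-4-one | C=CCOc1ccc2c(=O)c(-c3ccc(OC)cc3)coc2c1 | intermediate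
4 | 8-allyl-7-hydroxy-3-(4-methoxyphenyl)-4H-chromen-4-one | C=CCc1c(O)ccc2c(=O)c(-c3ccc(OC)cc3)coc12 | intermediate
5 | 8-allyl-7-methoxy-3-(4-methoxyphenyl)-4H-chromen-4-one | C=CCc1c(OC)ccc2c(=O)c(-c3ccc(OC)cc3)coc12 | intermediate
6 | 7-methoxy-3-(4-methoxyphenyl)-8-(2-oxopropyl)-4H-chromen-4-one | CC(=O)Cc1c(OC)ccc2c(=O)c(-c3ccc(OC)cc3)coc12 | intermediate
7 | 7-methoxy-3-(4-methoxyphenyl)-8-(3-oxobut-1-en-2-yl)-4H-chromen-4-one | CC(=O)C(=C)c1c(OC)ccc2c(=O)c(-c3ccc(OC)cc3)coc12 | intermediate
8 | 8-[3-(tert-butyldimethylsilyloxy)buta-1,3-dien-2-yl]-7-methoxy-3-(4-methoxyphenyl)-4H-chromen-4-one | C=C(O[Si](C)(C)C(C)(C)C)C(=C)c1c(OC)ccc2c(=O)c(-c3ccc(OC)cc3)coc12 | intermediate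
9 | but-3-yn-2-one | CC(=O)C#C | starting material
10 | 8-[5-acetyl-2-(tert-butyldimethylsilyloxy)cyclohexa-1,4-dien-1-yl]-7-methoxy-3-(4-methoxyphenyl)-4H-chromen-4-one | CC(=O)C1=CCC(O[Si](C)(C)C(C)(C)C)=C(c2c(OC)ccc3c(=O)c(-c4ccc(OC)cc4)coc23)C1 | intermediate
11 | 8-[5-acetyl-2-(tert-butyldimethylsilyloxy)phenyl]-7-methoxy-3-(4-methoxyphenyl)-4H-chromen-4-one | CC(=O)c1ccc(O[Si](C)(C)C(C)(C)C)c(-c2c(OC)ccc3c(=O)c(-c4ccc(OC)cc4)coc23)c1 | intermediate
12 | 8-(5-acetyl-2-methoxyphenyl)-7-methoxy-3-(4-methoxyphenyl)-4H-chromen-4-one | CC(=O)c1ccc(OC)c(-c2c(OC)ccc3c(=O)c(-c4ccc(OC)cc4)coc23)c1 | intermediate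
13 | methyl 2-{4-methoxy-3-[7-methoxy-3-(4-methoxyphenyl)-4-oxo-4H-chromen-8-yl]phenyl}acetate | COC(=O)Cc1ccc(OC)c(-c2c(OC)ccc3c(=O)c(-c4ccc(OC)cc4)coc23)c1 | intermediate
14 | 2-{4-methoxy-3-[7-methoxy-3-(4-methoxyphenyl)-4-oxo-4H-chromen-8-yl]phenyl}acetic acid | OC(=O)Cc1ccc(OC)c(-c2c(OC)ccc3c(=O)c(-c4ccc(OC)cc4)coc23)c1 | intermediate
15 | phloroglucinol (benzene-1,3,5-triol) | Oc1cc(O)cc(O)c1 | starting material
16 | 7-methoxy-8-{2-methoxy-5-[2-oxo-2-(2,4,6-trihydroxyphenyl)ethyl]phenyl}-3-(4-methoxyphenyl)-4H-chromen-4-one | O=C(Cc1ccc(OC)c(-c2c(OC)ccc3c(=O)c(-c4ccc(OC)cc4)coc23)c1)c1c(O)cc(O)cc1O | intermediate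
17 | 8-[5-(5,7-dihydroxy-4-oxo-4H-chromen-3-yl)-2-methoxyphenyl]-7-methoxy-3-(4-methoxyphenyl)-4H-chromen-4-one | COc1ccc(-c2coc3cc(O)cc(O)c3c2=O)cc1-c1c(OC)ccc2c(=O)c(-c3ccc(OC)cc3)coc12 | intermediate
18 | 8-[5-(5,7-dihydroxy-4-oxo-4H-chromen-3-yl)-2-hydroxyphenyl]-7-hydroxy-3-(4-hydroxyphenyl)-4H-chromen-4-one | O=c1c(-c2ccc(O)cc2)coc2c(-c3cc(-c4coc5cc(O)cc(O)c5c4=O)ccc3O)c(O)ccc12 | target

## Step count and least certain steps

Total step count: 13. Longest linear sequence: 13 steps (1 to 18); compounds 2, 9 and 15 are bought.

**Step 7 (key step).** The twisted, doubly ortho-substituted aryl group on C3 of the diene, next to the silyloxy group, may make the reactive s-cis geometry too rare. Long heating would then favour polymerisation of the ynone and hydrolysis or silyl migration of the enol ether over cycloaddition. Partial conjugation of the aryl ring could also erode para selectivity. The fallback abandons the ring construction and makes the biaryl bond directly. It sets out from 1 and returns at 12.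
- Iodination of 1 with N-iodosuccinimide at the position ortho to the 7-hydroxyl should give 8-iodoformononetin F1.
- Methylation (MeI, K2CO3) should give 8-iodo-7-methoxy-3-(4-methoxyphenyl)-4H-chromen-4-one F2.
- Suzuki–Miyaura coupling of F2 with commercial (5-acetyl-2-methoxyphenyl)boronic acid F3 (Pd(OAc)2, SPhos, K3PO4, PhMe/H2O, 100 °C) should give 12. A bulky biarylphosphine is needed because the biaryl has three ortho substituents.

**Step 5.** Methylenation may occur partly at the methyl group instead of the hindered benzylic carbon. Enone 7, a 1,1-disubstituted acceptor, may dimerise or polymerise on concentration. The fallback is a stepwise route through a storable Mannich base. It sets out from 6 and returns at 7.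
- Dimethyl(methylidene)ammonium iodide in refluxing MeCN should aminomethylate the more stable benzylic enol and give racemic 8-[1-(dimethylamino)-3-oxobutan-2-yl]-7-methoxy-3-(4-methoxyphenyl)-4H-chromen-4-one F4.
- Quaternisation with MeI should give the trimethylammonium iodide F5.
- Aqueous NaHCO3 with CH2Cl2 should eliminate trimethylamine just before step 6 and release 7.

**Step 10.** α-Methoxylation of the ketone and oxidation or nitration of the three anisole-type rings may compete with the aryl shift. The ortho-aryl substituent may slow migration. The fallback replaces the oxidative shift by a Wolff rearrangement. It sets out from 12 and returns at 13.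
- Enolisation of 12 with LiHMDS at −78 °C and trifluoroacetylation with 2,2,2-trifluoroethyl trifluoroacetate should give 4,4,4-trifluoro-1-{4-methoxy-3-[7-methoxy-3-(4-methoxyphenyl)-4-oxo-4H-chromen-8-yl]phenyl}butane-1,3-dione F6.
- Detrifluoroacetylative diazo transfer with methanesulfonyl azide and Et3N should give 8-[5-(2-diazoacetyl)-2-methoxyphenyl]-7-methoxy-3-(4-methoxyphenyl)-4H-chromen-4-one F7.
- Wolff rearrangement of F7 (AgO2CPh, Et3N, MeOH) should give the aryl ketene, which methanol traps as 13.

**Step 12.** The bulky, poorly soluble acid 14 may acylate phloroglucinol only slowly. Long heating in BF3·OEt2 may then cause O-acylation or partial ether cleavage, and the unprotected triol may be formylated on the ring in the second stage. The fallback uses a protected partner and separate steps. It sets out from 14 and returns at 18.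
- Acid 14 is activated with trifluoroacetic anhydride and acylates 1,3,5-trimethoxybenzene F8. This should give 7-methoxy-8-{2-methoxy-5-[2-oxo-2-(2,4,6-trimethoxyphenyl)ethyl]phenyl}-3-(4-methoxyphenyl)-4H-chromen-4-one F9.
- BCl3 at low temperature should cleave only the methyl ether chelated to the ketone. This should give 8-{5-[2-(2-hydroxy-4,6-dimethoxyphenyl)-2-oxoethyl]-2-methoxyphenyl}-7-methoxy-3-(4-methoxyphenyl)-4H-chromen-4-one F10.
- Heating F10 with N,N-dimethylformamide dimethyl acetal should close the pyranone. This should give 8-[5-(5,7-dimethoxy-4-oxo-4H-chromen-3-yl)-2-methoxyphenyl]-7-methoxy-3-(4-methoxyphenyl)-4H-chromen-4-one F11.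
- BBr3 should cleave all five methyl ethers of F11 and give 18.

## Further compounds

F1 | step 7 | 8-iodoformononetin (7-hydroxy-8-iodo-3-(4-methoxyphenyl)-4H-chromen-4-one) | O=c1c(-c2ccc(OC)cc2)coc2c(I)c(O)ccc12
F2 | step 7 | 8-iodo-7-methoxy-3-(4-methoxyphenyl)-4H-chromen-4-one | COc1ccc(-c2coc3c(I)c(OC)ccc3c2=O)cc1
F3 | step 7 | (5-acetyl-2-methoxyphenyl)boronic acid | CC(=O)c1ccc(OC)c(B(O)O)c1
F4 | step 5 | 8-[1-(dimethylamino)-3-oxobutan-2-yl]-7-methoxy-3-(4-methoxyphenyl)-4H-chromen-4-one (racemic) | CC(=O)C(CN(C)C)c1c(OC)ccc2c(=O)c(-c3ccc(OC)cc3)coc12
F5 | step 5 | {2-[7-methoxy-3-(4-methoxyphenyl)-4-oxo-4H-chromen-8-yl]-3-oxobutyl}trimethylammonium iodide (racemic) | CC(=O)C(C[N+](C)(C)C)c1c(OC)ccc2c(=O)c(-c3ccc(OC)cc3)coc12.[I-]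
F6 | step 10 | 4,4,4-trifluoro-1-{4-methoxy-3-[7-methoxy-3-(4-methoxyphenyl)-4-oxo-4H-chromen-8-yl]phenyl}butane-1,3-dione | O=C(CC(=O)C(F)(F)F)c1ccc(OC)c(-c2c(OC)ccc3c(=O)c(-c4ccc(OC)cc4)coc23)c1
F7 | step 10 | 8-[5-(2-diazoacetyl)-2-methoxyphenyl]-7-methoxy-3-(4-methoxyphenyl)-4H-chromen-4-one | [N-]=[N+]=CC(=O)c1ccc(OC)c(-c2c(OC)ccc3c(=O)c(-c4ccc(OC)cc4)coc23)c1
F8 | step 12 | 1,3,5-trimethoxybenzene | COc1cc(OC)cc(OC)c1
F9 | step 12 | 7-methoxy-8-{2-methoxy-5-[2-oxo-2-(2,4,6-trimethoxyphenyl)ethyl]phenyl}-3-(4-methoxyphenyl)-4H-chromen-4-one | O=C(Cc1ccc(OC)c(-c2c(OC)ccc3c(=O)c(-c4ccc(OC)cc4)coc23)c1)c1c(OC)cc(OC)cc1OC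
F10 | step 12 | 8-{5-[2-(2-hydroxy-4,6-dimethoxyphenyl)-2-oxoethyl]-2-methoxyphenyl}-7-methoxy-3-(4-methoxyphenyl)-4H-chromen-4-one | O=C(Cc1ccc(OC)c(-c2c(OC)ccc3c(=O)c(-c4ccc(OC)cc4)coc23)c1)c1c(O)cc(OC)cc1OC
F11 | step 12 | 8-[5-(5,7-dimethoxy-4-oxo-4H-chromen-3-yl)-2-methoxyphenyl]-7-methoxy-3-(4-methoxyphenyl)-4H-chromen-4-one | COc1ccc(-c2coc3cc(OC)cc(OC)c3c2=O)cc1-c1c(OC)ccc2c(=O)c(-c3ccc(OC)cc3)coc12
A1 | alternative 1 | methyl 2-{4-methoxy-3-[7-methoxy-3-(4-methoxyphenyl)-4-oxo-4H-chromen-8-yl]phenyl}acetate (identical with 13) | COC(=O)Cc1ccc(OC)c(-c2c(OC)ccc3c(=O)c(-c4ccc(OC)cc4)coc23)c1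
A2 | alternative 1 | methyl 2-[3-(2-hydroxy-3-iodo-6-methoxyphenyl)-4-methoxyphenyl]acetate | COC(=O)Cc1ccc(OC)c(-c2c(OC)ccc(I)c2O)c1
A3 | alternative 1 | 4-[(E)-2-(4-methoxyphenyl)ethenyl]morpholine | COc1ccc(/C=C/N2CCOCC2)cc1
A4 | alternative 1 | carbon monoxide | [C-]#[O+]
A5 | alternative 2 | 2-(5-bromo-2-methoxyphenyl)-3-(triisopropylsilyloxy)phenol | COc1ccc(Br)cc1-c1c(O)cccc1O[Si](C(C)C)(C(C)C)C(C)C
A6 | alternative 2 | {[(5-bromo-2-methoxyphenyl)ethynyl]oxy}triisopropylsilane | COc1ccc(Br)cc1C#CO[Si](C(C)C)(C(C)C)C(C)C
A7 | alternative 2 | cyclobut-2-en-1-one | O=C1C=CC1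
A8 | alternative 3 | dioxasilepine-bridged 8,3'-biisoflavone trimethyl ether (cyclic di-tert-butylsilylene diether of the daidzein 7-oxygen and the genistein 4'-oxygen) | O=c1c(-c2ccc(OC)cc2)coc2c3c(ccc12)O[Si](C(C)(C)C)(C(C)(C)C)Oc1ccc(-c2coc4cc(OC)cc(OC)c4c2=O)cc1-3
A9 | alternative 3 | di-tert-butyl{[8-iodo-3-(4-methoxyphenyl)-4-oxo-4H-chromen-7-yl]oxy}[4-(5,7-dimethoxy-4-oxo-4H-chromen-3-yl)phenoxy]silane | O=c1c(-c2ccc(OC)cc2)coc2c(I)c(O[Si](C(C)(C)C)(C(C)(C)C)Oc3ccc(-c4coc5cc(OC)cc(OC)c5c4=O)cc3)ccc12
A10 | alternative 3 | 3-(4-hydroxyphenyl)-5,7-dimethoxy-4H-chromen-4-one | COc1cc(OC)c2c(=O)c(-c3ccc(O)cc3)coc2c1
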